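**Strategy.** Ring A is disconnected from the C4a–C8a edge of ring C, so the flavonol is traced to a kojic-acid-derived 4-pyranone that already carries O3 and the C2 aryl group. One photochemical–thermal operation joins a diazoacetyl group on the future C8a with tert-butoxyacetylene and builds the whole benzene ring (C8–C8a, C5–C6, C7–C8, C4a–C5). It exploits the C5-OH, C6-H, C7-O, C8-H pattern of ring A, the resorcinol pattern that a vinylketene plus an alkoxyalkyne delivers, and the 3-oxy-4-pyranone identity of ring C. The precursor is a 6-aryl-5-(methoxymethoxy)-4-pyranone with a 2-diazoacetyl group; 5-OH emerges free, O3 and O7 under acid-labile groups.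

Key step: step 7

**Remarks on the chemistry**
- Assumption: the target is taken as the free bis(hydrogen sulfate) as drawn. It is liberated only in the last operation from its bis(triethylammonium) salt 21 and kept cold, because aryl hydrogen sulfates (the 3-sulfate most of all) hydrolyse under their own acidity.
- Pyranone intermediates carry kojic acid locants (O1, C2 exocyclic carbon, C5 oxygen, C6 aryl). From step 7 on, flavone locants are used.
- The diazoketone is excited with violet-blue light at its long-wavelength band, where neither the arylpyranone nor the 5-hydroxyflavone product should absorb appreciably.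
- tert-Butoxyacetylene extrudes isobutene to give ketene on warming, so the excess is stripped cold before the thermal stage.
- If the 7-O-tert-butyl group is lost early, the material still converges on 19 in step 8.
- The diazo group is introduced with TMSCHN2 on an acid chloride made without HCl, so the MOM enol ether and the acyl-activated pyranone C=C are not put at risk.
- Step 6 generates dichloroacetylene transiently (inert atmosphere, no isolation). Diazoketone 8 is handled cold and shielded from light.

**Route**

Step 1
Reactants: 1 kojic acid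
Product: 2 6-bromokojic acid (6-bromo-5-hydroxy-2-(hydroxymethyl)-4H-pyran-4-one)
Conditions: NBS (1.05 equiv), DMF, 0 °C to rt
Reagents that add atoms: N-bromosuccinimide, O=C1CCC(=O)N1Br
Why: Electrophilic bromination of the enol should go to C6, the only carbon ortho to the enolic 5-OH and the site at which kojic acid takes electrophiles, while the hydroxymethyl group is inert to NBS.

Step 2
Reactants: 2 6-bromokojic acid
Product: 3 6-bromo-2-(hydroxymethyl)-5-(methoxymethoxy)-4H-pyran-4-one
Conditions: MOMCl (1.1 equiv), K2CO3, acetone, 0 °C to rt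
Reagents that add atoms: chloromethyl methyl ether, COCCl
Why: Williamson-type O-alkylation in which carbonate deprotonates only the acidic enolic 5-OH (a vinylogous carboxylic acid), so one equivalent of MOMCl should leave the neutral primary alcohol untouched.

Step 3
Reactants: 3 6-bromo-2-(hydroxymethyl)-5-(methoxymethoxy)-4H-pyran-4-one; 4 3,4-bis(benzyloxy)phenylboronic acid
Product: 5 6-[3,4-bis(benzyloxy)phenyl]-2-(hydroxymethyl)-5-(methoxymethoxy)-4H-pyran-4-one
Conditions: Pd(dppf)Cl2 (3 mol%), K3PO4, 1,4-dioxane/H2O (9:1), 70 °C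
Reagents that add atoms: none
Why: Suzuki–Miyaura coupling in which the C6–Br bond, a vinylogous acyl bromide, adds readily to zerovalent palladium, and a phosphate base in a mostly organic medium limits addition–elimination by hydroxide at the same carbon.

Step 4
Reactants: 5 6-[3,4-bis(benzyloxy)phenyl]-2-(hydroxymethyl)-5-(methoxymethoxy)-4H-pyran-4-one
Product: 6 6-[3,4-bis(benzyloxy)phenyl]-5-(methoxymethoxy)-4-oxo-4H-pyran-2-carboxylic acid
Conditions: TEMPO (20 mol%), PhI(OAc)2 (2.2 equiv), MeCN/H2O (1:1), rt
Reagents that add atoms: water, O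
Why: Oxoammonium (TEMPO) oxidation in aqueous acetonitrile should take the activated primary alcohol through the hydrated aldehyde to the acid under nearly neutral conditions that spare the MOM and benzyl ethers.

Step 5
Reactants: 6 6-[3,4-bis(benzyloxy)phenyl]-5-(methoxymethoxy)-4-oxo-4H-pyran-2-carboxylic acid
Product: 8 2-diazo-1-[6-(3,4-bis(benzyloxy)phenyl)-5-(methoxymethoxy)-4-oxo-4H-pyran-2-yl]ethan-1-one, via acid chloride 7 (not isolated)
Conditions: 1-chloro-N,N,2-trimethylprop-1-en-1-amine (1.1 equiv), CH2Cl2, 0 °C to rt; then TMSCHN2 (2 equiv), MeCN/THF, 0 °C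
Reagents that add atoms: trimethylsilyldiazomethane, C[Si](C)(C)C=[N+]=[N-]
Why: The α-chloroenamine forms the acid chloride with an amide as the only by-product (no HCl, so the MOM enol ether survives), and C-acylation of the silyldiazomethane with loss of the silyl group to chloride (the first stage of an Arndt–Eistert sequence) should give the diazoketone, the bulky reagent at 0 °C being slow to add as a dipole across the pyranone C=C.

Step 6
Reactants: 9 trichloroethylene; 10 potassium tert-butoxide
Product: 14 tert-butoxyacetylene, via dichlorovinyl ether 11 (not isolated), via chloroalkyne 12 (not isolated), via lithium acetylide 13 (not isolated)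
Conditions: THF, −40 °C to rt; n-BuLi (2.3 equiv), −78 to −40 °C; H2O, −78 to 0 °C; distil below 30 °C
Reagents that add atoms: none
Why: Alkoxide-induced dehydrochlorination to dichloroacetylene and anti addition of tert-butoxide give the dichlorovinyl ether, which n-BuLi should convert by β-elimination and chlorine–lithium exchange into the lithium alkoxyacetylide that water protonates (the standard trichloroethylene route to ynol ethers).

Step 7
Reactants: 8 2-diazo-1-[6-(3,4-bis(benzyloxy)phenyl)-5-(methoxymethoxy)-4-oxo-4H-pyran-2-yl]ethan-1-one; 14 tert-butoxyacetylene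
Product: 18 2-[3,4-bis(benzyloxy)phenyl]-7-tert-butoxy-5-hydroxy-3-(methoxymethoxy)-4H-chromen-4-one, via pyranonylketene 15 (not isolated), via cyclobutenone 16 (not isolated), via dienylketene 17 (not isolated)
Conditions: 14 (3 equiv), CH2Cl2 (0.02 M, degassed), hν (LED, ca. 425 nm), 15 °C; evaporate below 25 °C; toluene, 80 °C
Reagents that add atoms: none
Why: Proposed new method: excitation of the long-wavelength diazoketone band expels N2 and the Wolff shift of the pyranone carbon C8a onto the diazo carbon (future C8) gives ketene 15, whose electrophilic carbonyl carbon (future C5) is attacked by the unsubstituted alkyne terminus in a [2+2] cycloaddition that forms C5–C6 and C7–C8 in cyclobutenone 16. At 80 °C 16 should open by a reversible conrotatory 4π electrocyclic reaction to dienylketene 17, whose isomer with ketene and pyranone cis closes ring A by a thermally allowed disrotatory 6π electrocyclisation onto C4a (C4a–C5), and enolisation of the doubly activated C4a–H then gives the chelated C5 phenol. The closest known reaction type is the photochemical Danheiser benzannulation of aryl, heteroaryl and alkenyl α-diazoketones with alkoxy- and siloxyalkynes, in which a 4-pyranone C=C has not yet served as the 2π end of the closing triene. No stereocenter is formed. The step needs regiocontrol in the [2+2], secured by the polarity of ketene and ynol ether that places O7 meta to 5-OH, and site control in the closure, secured because C4a is the only carbon neighbour of C8a (the other neighbour is O1) and, as the β-carbon of the ring enol ether, is matched to the electrophilic ketene carbon. Excess alkyne is removed cold before heating so that ketene from its retro-ene decomposition cannot acylate the product.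

Step 8
Reactants: 18 2-[3,4-bis(benzyloxy)phenyl]-7-tert-butoxy-5-hydroxy-3-(methoxymethoxy)-4H-chromen-4-one
Product: 19 3',4'-di-O-benzylquercetin (2-[3,4-bis(benzyloxy)phenyl]-3,5,7-trihydroxy-4H-chromen-4-one)
Conditions: HCl (2 M in MeOH), THF, 45 °C
Reagents that add atoms: none
Why: Acid-catalysed acetal exchange with methanol should remove the enol MOM ether and E1 cleavage the aryl tert-butyl ether, while benzyl aryl ethers are stable to methanolic HCl and methanol intercepts the formaldehyde equivalent and the tert-butyl cation before they can alkylate ring A.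

Step 9
Reactants: 19 3',4'-di-O-benzylquercetin
Product: 20 bis(triethylammonium) 3',4'-di-O-benzylquercetin 3,7-bis(sulfate)
Conditions: SO3·NEt3 (3 equiv), Et3N (1 equiv), DMF, 40 °C
Reagents that add atoms: sulfur trioxide–triethylamine complex, CC[N+](CC)(CC)S(=O)(=O)[O-]
Why: O-sulfation of phenols by a sulfur trioxide–amine complex should take 7-OH (the most acidic) and 3-OH, whereas 5-OH is held in a six-membered hydrogen bond to the C4 carbonyl and characteristically stays free with such reagents, and the catechol is blocked as benzyl ethers.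

Step 10
Reactants: 20 bis(triethylammonium) 3',4'-di-O-benzylquercetin 3,7-bis(sulfate)
Product: 22 quercetin 3,7-di-O-sulfate, via triethylammonium salt 21 (not isolated)
Conditions: H2 (1 atm), Pd/C (10 wt% Pd), MeOH/H2O, rt; filter; sulfonic acid resin (H+ form), H2O, 0–5 °C; freeze-dry
Reagents that add atoms: none
Why: Catalytic hydrogenolysis should cleave the two benzyl aryl ethers without touching aryl sulfate salts or the flavonol C2=C3 bond, and cation exchange then replaces triethylammonium by protons, the acid form being kept cold and freeze-dried at once to avoid autocatalytic loss of sulfate.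

**Compound list**

1 | kojic acid (5-hydroxy-2-(hydroxymethyl)-4H-pyran-4-one) | OCc1cc(=O)c(O)co1 | starting material
2 | 6-bromokojic acid (6-bromo-5-hydroxy-2-(hydroxymethyl)-4H-pyran-4-one) | OCc1cc(=O)c(O)c(Br)o1 | intermediate
3 | 6-bromo-2-(hydroxymethyl)-5-(methoxymethoxy)-4H-pyran-4-one | OCc1cc(=O)c(OCOC)c(Br)o1 | intermediate
4 | 3,4-bis(benzyloxy)phenylboronic acid | OB(O)c1ccc(OCc2ccccc2)c(OCc2ccccc2)c1 | starting material
5 | 6-[3,4-bis(benzyloxy)phenyl]-2-(hydroxymethyl)-5-(methoxymethoxy)-4H-pyran-4-one | OCc1cc(=O)c(OCOC)c(-c2ccc(OCc3ccccc3)c(OCc3ccccc3)c2)o1 | intermediate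
6 | 6-[3,4-bis(benzyloxy)phenyl]-5-(methoxymethoxy)-4-oxo-4H-pyran-2-carboxylic acid | O=C(O)c1cc(=O)c(OCOC)c(-c2ccc(OCc3ccccc3)c(OCc3ccccc3)c2)o1 | intermediate
7 | 6-[3,4-bis(benzyloxy)phenyl]-5-(methoxymethoxy)-4-oxo-4H-pyran-2-carbonyl chloride | O=C(Cl)c1cc(=O)c(OCOC)c(-c2ccc(OCc3ccccc3)c(OCc3ccccc3)c2)o1 | intermediate (not isolated)
8 | 2-diazo-1-[6-(3,4-bis(benzyloxy)phenyl)-5-(methoxymethoxy)-4-oxo-4H-pyran-2-yl]ethan-1-one | [N-]=[N+]=CC(=O)c1cc(=O)c(OCOC)c(-c2ccc(OCc3ccccc3)c(OCc3ccccc3)c2)o1 | intermediate
9 | trichloroethylene | ClC=C(Cl)Cl | starting material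
10 | potassium tert-butoxide | CC(C)(C)[O-].[K+] | starting material
11 | (E)-1-tert-butoxy-1,2-dichloroethene | Cl/C=C(/Cl)OC(C)(C)C | intermediate (not isolated)
12 | 2-[(chloroethynyl)oxy]-2-methylpropane | ClC#COC(C)(C)C | intermediate (not isolated)
13 | lithium tert-butoxyacetylide | [Li]C#COC(C)(C)C | intermediate (not isolated)
14 | tert-butoxyacetylene | C#COC(C)(C)C | intermediate
15 | 2-[6-(3,4-bis(benzyloxy)phenyl)-5-(methoxymethoxy)-4-oxo-4H-pyran-2-yl]ethen-1-one (ketene) | O=C=Cc1cc(=O)c(OCOC)c(-c2ccc(OCc3ccccc3)c(OCc3ccccc3)c2)o1 | intermediate (not isolated)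
16 | 3-tert-butoxy-4-[6-(3,4-bis(benzyloxy)phenyl)-5-(methoxymethoxy)-4-oxo-4H-pyran-2-yl]cyclobut-2-en-1-one (racemic) | O=C1C=C(OC(C)(C)C)C1c1cc(=O)c(OCOC)c(-c2ccc(OCc3ccccc3)c(OCc3ccccc3)c2)o1 | intermediate (not isolated)
17 | (3E)-3-tert-butoxy-4-[6-(3,4-bis(benzyloxy)phenyl)-5-(methoxymethoxy)-4-oxo-4H-pyran-2-yl]buta-1,3-dien-1-one | O=C=C/C(OC(C)(C)C)=C\c1cc(=O)c(OCOC)c(-c2ccc(OCc3ccccc3)c(OCc3ccccc3)c2)o1 | intermediate (not isolated)
18 | 2-[3,4-bis(benzyloxy)phenyl]-7-tert-butoxy-5-hydroxy-3-(methoxymethoxy)-4H-chromen-4-one | COCOc1c(-c2ccc(OCc3ccccc3)c(OCc3ccccc3)c2)oc2cc(OC(C)(C)C)cc(O)c2c1=O | intermediate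
19 | 3',4'-di-O-benzylquercetin (2-[3,4-bis(benzyloxy)phenyl]-3,5,7-trihydroxy-4H-chromen-4-one) | O=c1c(O)c(-c2ccc(OCc3ccccc3)c(OCc3ccccc3)c2)oc2cc(O)cc(O)c12 | intermediate
20 | bis(triethylammonium) 3',4'-di-O-benzylquercetin 3,7-bis(sulfate) | O=c1c(OS(=O)(=O)[O-])c(-c2ccc(OCc3ccccc3)c(OCc3ccccc3)c2)oc2cc(OS(=O)(=O)[O-])cc(O)c12.CC[NH+](CC)CC.CC[NH+](CC)CC | intermediate
21 | bis(triethylammonium) quercetin 3,7-bis(sulfate) | O=c1c(OS(=O)(=O)[O-])c(-c2ccc(O)c(O)c2)oc2cc(OS(=O)(=O)[O-])cc(O)c12.CC[NH+](CC)CC.CC[NH+](CC)CC | intermediate (not isolated)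
22 | quercetin 3,7-di-O-sulfate | O=c1c(OS(=O)(=O)O)c(-c2ccc(O)c(O)c2)oc2cc(OS(=O)(=O)O)cc(O)c12 | target

**Step count and risk**

Total steps: 10. Longest linear sequence: 9 steps (kojic acid through steps 1–5 and 7–10); step 6 is a one-step side branch.

Steps most likely to fail:

1. Step 7 (benzannulation). The pyranonylketene may dimerise or be lost to other photoreactions, or the dienylketene may fail to close onto the electron-poor pyranone carbon C4a, so ring A would not form. The fallback uses known chemistry, sets out from boronic acid 4 and comes back at 19, building ring C onto a preformed ring A. Commercial 5,7-dihydroxychromone is converted with NaH and MOMCl in DMF into 5,7-bis(methoxymethoxy)-4H-chromen-4-one F1. F1 is arylated at C2 with 4 by the oxidative Heck coupling of chromones with arylboronic acids (Pd(OAc)2 catalyst, O2 or benzoquinone as terminal oxidant) to give 2-[3,4-bis(benzyloxy)phenyl]-5,7-bis(methoxymethoxy)-4H-chromen-4-one F2. Dimethyldioxirane in acetone/CH2Cl2 at 0 °C epoxidises C2=C3 to the flavone 2,3-epoxide F3. Methanolic HCl then opens the epoxide to the 3-hydroxyflavone and removes both MOM groups, giving 19, from which steps 9 and 10 follow unchanged.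

2. Step 5 (diazoketone). C-acylation of the silyldiazomethane by the hindered, electron-poor acid chloride may be slow, leaving room for dipolar addition of the diazoalkane to the pyranone C=C or for cleavage of the MOM ether by chlorosilane. The fallback sets out from acid 6 (through its chloride 7) and comes back at 8; it delivers the diazo group by sulfonyl azide transfer and uses no diazoalkane. Negishi acylation of 7 with MeZnCl (Pd(PPh3)4 catalyst, THF, 0 °C) should give 2-acetyl-6-[3,4-bis(benzyloxy)phenyl]-5-(methoxymethoxy)-4H-pyran-4-one F4. Its lithium enolate (LiN(SiMe3)2, THF, −78 °C) is trifluoroacetylated with 2,2,2-trifluoroethyl trifluoroacetate to the 4,4,4-trifluoro-1-(pyranonyl)butane-1,3-dione F5. Detrifluoroacetylative diazo transfer with methanesulfonyl azide, Et3N and water in MeCN then gives 8.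

3. Step 3 (Suzuki coupling). Base may add to the bromine-bearing carbon with ring opening, or hydrodebromination and protodeboronation of the electron-rich boronic acid may outrun transmetalation. The fallback reverses the polarity of the coupling, sets out from kojic acid 1, comes back at 5 and also bypasses steps 1 and 2. Selective O-alkylation (K2CO3, MOMCl) gives 2-(hydroxymethyl)-5-(methoxymethoxy)-4H-pyran-4-one F6, and TBSCl/imidazole gives its silyl ether 2-[(tert-butyldimethylsilyloxy)methyl]-5-(methoxymethoxy)-4H-pyran-4-one F7. Directed zincation with TMPZnCl·LiCl at C6–H (flanked by the ring oxygen and the MOM ether) gives the pyranonylzinc chloride F8. Negishi coupling of F8 with 4-bromo-1,2-bis(benzyloxy)benzene (Pd(OAc)2/SPhos, THF, 50 °C) gives the 6-aryl silyl ether F9. Bu4NF in THF then frees the primary alcohol to give 5.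

**Further compounds**

F1 | step 7 | 5,7-bis(methoxymethoxy)-4H-chromen-4-one | COCOc1cc(OCOC)c2c(=O)ccoc2c1
F2 | step 7 | 2-[3,4-bis(benzyloxy)phenyl]-5,7-bis(methoxymethoxy)-4H-chromen-4-one | COCOc1cc(OCOC)c2c(=O)cc(-c3ccc(OCc4ccccc4)c(OCc4ccccc4)c3)oc2c1
F3 | step 7 | 2-[3,4-bis(benzyloxy)phenyl]-2,3-epoxy-5,7-bis(methoxymethoxy)-2,3-dihydro-4H-chromen-4-one (racemic, cis-fused; one enantiomer drawn) | COCOc1cc(OCOC)c2C(=O)[C@H]3O[C@@]3(c4ccc(OCc5ccccc5)c(OCc5ccccc5)c4)Oc2c1
F4 | step 5 | 2-acetyl-6-[3,4-bis(benzyloxy)phenyl]-5-(methoxymethoxy)-4H-pyran-4-one | CC(=O)c1cc(=O)c(OCOC)c(-c2ccc(OCc3ccccc3)c(OCc3ccccc3)c2)o1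
F5 | step 5 | 4,4,4-trifluoro-1-[6-(3,4-bis(benzyloxy)phenyl)-5-(methoxymethoxy)-4-oxo-4H-pyran-2-yl]butane-1,3-dione | O=C(CC(=O)C(F)(F)F)c1cc(=O)c(OCOC)c(-c2ccc(OCc3ccccc3)c(OCc3ccccc3)c2)o1
F6 | step 3 | 2-(hydroxymethyl)-5-(methoxymethoxy)-4H-pyran-4-one | OCc1cc(=O)c(OCOC)co1
F7 | step 3 | 2-[(tert-butyldimethylsilyloxy)methyl]-5-(methoxymethoxy)-4H-pyran-4-one | CC(C)(C)[Si](C)(C)OCc1cc(=O)c(OCOC)co1
F8 | step 3 | {6-[(tert-butyldimethylsilyloxy)methyl]-3-(methoxymethoxy)-4-oxo-4H-pyran-2-yl}zinc chloride | CC(C)(C)[Si](C)(C)OCc1cc(=O)c(OCOC)c([Zn]Cl)o1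
F9 | step 3 | 6-[3,4-bis(benzyloxy)phenyl]-2-[(tert-butyldimethylsilyloxy)methyl]-5-(methoxymethoxy)-4H-pyran-4-one | CC(C)(C)[Si](C)(C)OCc1cc(=O)c(OCOC)c(-c2ccc(OCc3ccccc3)c(OCc3ccccc3)c2)o1
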